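At the last oak reading, 54.0% of the charge is neither target nor isomer of the product.

| setting | oak | maple | east | north-east |
|---|---|---|---|---|
| starting material | 0.60 M | 2.4 M | 1.2 M | 1.2 M |
| temperature | 80 °C | 92 °C | 100 °C | 85 °C |
| remark | run made earlier | run made earlier |  |  |
| time |  |  | 10 min | 10 min |

| run | time / min | target / % | isomer of the product / % |
|---|---|---|---|
| oak | 2.50 | 7 | 1 |
| oak | 5.00 | 16 | 2 |
| oak | 15.0 | 26 | 4 |
| oak | 30.0 | 31 | 15 |
| maple | 1.50 | 32 | 2 |
| maple | 4.00 | 47 | 12 |
| maple | 8.00 | 48 | 22 |
| maple | 12.0 | 43 | 33 |

(each reading ± 2 percentage points)

- percentages count the starting material that a species holds: one target or isomer of the product counts as two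
- the numbers in the tables scatter by 2 percentage points (one standard deviation)

* the flask that comes out highest in share of target in all that became target or isomer of the product, or "all alike" when all lie within 1.5 percentage points (east / north-east / all alike)
* share of target in all that became target or isomer of the product, east
* share of target in all that became target or isomer of the product, north-east

Two of us argue at the board, and I start from that leftover. I take isomer of the product to come from target, so I read a rate constant as isomer gained per minute per target standing. Oak, between 15.0 min and 30.0 min, reads 0.0257 min⁻¹. Maple, between 4.00 min and 12.0 min, reads 0.0583 min⁻¹. Both are readings, and they carry the scatter of 2 percentage points. Stretched by a constant factor per degree, they give 0.0362 min⁻¹ for north-east and 0.101 min⁻¹ for east.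

I carry the isomer clock, that constant times the time in the flask: 0.362 for north-east and 1.01 for east. My view is that target builds evenly, so the average target has stood for half the run. Isomer over target is then 0.5 of the clock, and the share of target, the selectivity, is one over one plus that ratio. This gives 66.5% for east and 84.7% for north-east.

The forecast holds a chain with “target → isomer (first order)”, takes 0.155 per minute for east, and says 38% for east, 81% for north-east, and north-east highest. We name the same flask but differ over east, where my share is higher.

The simulation gives 48.7% for east, with target 33.6% and isomer of the product 35.4%, and 80.4% for north-east, so north-east is highest. In east I miss by 18 points and the forecast by 11 points, so I lose.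

    target ⇌ isomer of the product (K = 1.80, k = 0.00260 s⁻¹, Ea = 109 kJ mol⁻¹, ΔH = −60.0 kJ mol⁻¹)
    2 starting material ⇌ target (K = 2.50 M⁻¹, k = 0.00230 M⁻¹ s⁻¹, Ea = 75.0 kJ mol⁻¹, ΔH = 16.0 kJ mol⁻¹)
    (constants at 100 °C)

In north-east at 10.0 min, target is made 1.46 times as fast as it is used up, each step taken net. The half-life of target in north-east by the forward step to isomer of the product alone, 19 min, is longer than that time. On clock 0.362 my rule gave 84.7% for that flask. My view has its region early, in the same north-east flask read at 2.5 min, with 78% of the starting material left. There the clock stands at 0.0905, the rule gives 95.7%, and the flask gives 95.3%.

(Readings and results come from a simulation for substances that don't exist, noise included.)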